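**Retrosynthetic overview**

1. Labdane numbering is used: decalin C1–C10, C17 on C8, C18/C19 on C4, C20 on C10, chain C11–C12 on C9, butenolide C13(=C14)–C15–O–C16(=O). The C12–C13 bond comes last, by B-alkyl Suzuki–Miyaura coupling of a C9 vinyl group (C11=C12) with commercial 3-bromofuran-2(5H)-one.
2. The C17, C18 and C19 hydroxymethyl groups come from three methyl esters in one LiAlH4 reduction. Before that, C8 is set by thermodynamic epimerisation of its axial ester and the vinyl group is made from the C11 aldehyde. No protecting group is used.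
3. Rings A and B are closed together (bonds C5–C10 and C8–C9) by an enantioselective intramolecular Diels–Alder reaction of an open-chain, achiral (E,E,E)-trienal: C5=C6–C7=C8 dienoate plus C9=C10 enal, linked by C1–C4.
4. Enabling feature: ring B is a cyclohexane whose C9 carries the exocyclic carbon C11 (as a formyl group it activates C9=C10) and whose C8 carries C17 (as an ester it ends the diene and later allows epimerisation). The four ring A carbons C1–C4, with the gem-disubstituted quaternary C4, are the tether.
5. The trienal is assembled from dimethyl allylmalonate and propynal (Michael addition), a Wittig extension, hydroboration/Suzuki coupling with (E)-3-bromobut-2-en-1-ol, and MnO2 oxidation.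

Key step: step 6

Assumption: the (S)-configured oxazaborolidinium catalyst of step 6 is taken to expose the enal face that leads to 11; if the sense of induction proves opposite, the (R)-catalyst from (R)-diphenylprolinol is used. Propynal (5) is taken as a commercial reagent, distilled before use.

**Route**

Step 1
Reactants: 1 but-2-yn-1-ol
Product: 3 (E)-3-bromobut-2-en-1-ol, via O-zirconated alkenylzirconocene chloride 2 (not isolated)
Conditions: Cp2Zr(H)Cl (2.2 equiv), THF, rt; then N-bromosuccinimide, –78 → 0 °C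
Reagents that add atoms: N-bromosuccinimide, O=C1CCC(=O)N1Br
Why: Hydrozirconation adds Zr–H syn across the alkyne and, after equilibration with the excess hydride, should place zirconium on the less hindered methyl-bearing carbon, and bromodezirconation with retention then gives the (E)-alkenyl bromide (hydrozirconation–halogenation).

Step 2
Reactants: 4 dimethyl 2-allylmalonate; 5 propynal
Product: 6 dimethyl 2-allyl-2-[(E)-3-oxoprop-1-en-1-yl]malonate
Conditions: NaH (10 mol %), THF, –20 °C → rt, slow addition of 5; then DABCO (10 mol %), rt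
Reagents that add atoms: none
Why: Base-catalysed Michael addition of the malonate anion to the ynal creates the quaternary C4 and the C5=C6 bond, DABCO should equilibrate the enal to the unhindered (E)-isomer by reversible addition–elimination, and the mixture is kept at or below room temperature so that the 3,3-diester 1,5-diene does not undergo Cope rearrangement.

Step 3
Reactants: 6 dimethyl 2-allyl-2-[(E)-3-oxoprop-1-en-1-yl]malonate
Product: 7 dimethyl 2-allyl-2-[(1E,3E)-5-methoxy-5-oxopenta-1,3-dien-1-yl]malonate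
Conditions: Ph3P=CHCO2Me (1.2 equiv), CH2Cl2, rt
Reagents that add atoms: methyl (triphenylphosphoranylidene)acetate, COC(=O)C=P(c1ccccc1)(c1ccccc1)c1ccccc1
Why: Wittig olefination with a stabilised ylide extends the enal to the (2E,4E)-dienoate, the new C7=C8 bond being formed (E)-selectively.

Step 4
Reactants: 7 dimethyl 2-allyl-2-[(1E,3E)-5-methoxy-5-oxopenta-1,3-dien-1-yl]malonate; 3 (E)-3-bromobut-2-en-1-ol
Product: 9 dimethyl 2-[(E)-6-hydroxy-4-methylhex-4-en-1-yl]-2-[(1E,3E)-5-methoxy-5-oxopenta-1,3-dien-1-yl]malonate, via B-alkyl-9-BBN 8 (not isolated)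
Conditions: 9-BBN-H (1.1 equiv), THF, 0 °C → rt; then aq. K3PO4 (3 mol/L), 3, PdCl2(dppf) (5 mol %; dppf = 1,1'-bis(diphenylphosphino)ferrocene), AsPh3 (10 mol %), DMF, 50 °C
Reagents that add atoms: none
Why: 9-BBN should hydroborate only the terminal allyl alkene (anti-Markovnikov, the conjugated dienoate being inert), and the B-alkyl Suzuki–Miyaura coupling with the alkenyl bromide proceeds with retention of the (E)-geometry and joins C1 to C10.

Step 5
Reactants: 9 dimethyl 2-[(E)-6-hydroxy-4-methylhex-4-en-1-yl]-2-[(1E,3E)-5-methoxy-5-oxopenta-1,3-dien-1-yl]malonate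
Product: 10 dimethyl 2-[(1E,3E)-5-methoxy-5-oxopenta-1,3-dien-1-yl]-2-[(E)-4-methyl-6-oxohex-4-en-1-yl]malonate
Conditions: MnO2 (15 equiv), CH2Cl2, rt
Reagents that add atoms: none
Why: MnO2 oxidises the allylic alcohol chemoselectively to the (E)-enal without touching the esters or the diene (allylic oxidation).

Step 6
Reactants: 10 dimethyl 2-[(1E,3E)-5-methoxy-5-oxopenta-1,3-dien-1-yl]-2-[(E)-4-methyl-6-oxohex-4-en-1-yl]malonate
Product: 11 trimethyl (5S,8R,9R,10R)-9-formyl-10-methyl-trans-octal-6-ene-4,4,8-tricarboxylate (labdane numbering; C20, the formyl group and the C8 ester all on the α face, C5-H on the β face)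
Conditions: (S)-B-(2-methylphenyl)oxazaborolidine from (S)-α,α-diphenylprolinol (20 mol %), HNTf2 (18 mol %), CH2Cl2, –40 → 0 °C
Reagents that add atoms: none
Why: Proposed new method: the protonated oxazaborolidine is a chiral cationic boron Lewis acid that binds the formyl oxygen of the (E)-enal and lowers its LUMO, after which the C5=C6–C7=C8 diene adds suprafacially across C9=C10 in a concerted, asynchronous [4+2] cycloaddition in which the C5–C10 bond (β-carbon of the enal) runs ahead of the C8–C9 bond; the closest known reaction type is the cationic-oxazaborolidine-catalysed enantioselective intramolecular Diels–Alder reaction of (E,E,E)-trienals that carry a β-monosubstituted enal, here extended to a β,β-disubstituted enal and a diene with an ester terminus. Ring B closes by the [4+2] union itself (cyclohexene with the new C6=C7 bond), and ring A closes as the six-membered tether ring C10–C1–C2–C3–C4–C5 in a chair-like fused (type 1) mode when C5 bonds to C10. The trans ring fusion (C5-H anti to C20) should follow from the endo transition state with the catalyst-bound formyl group under the diene and the tether anti, C9 from the (E)-geometry of the enal (C11 cis to C20), C8 from the (E)-geometry of C7=C8 (ester cis to C11, to be corrected in step 9), and the absolute configuration from the catalyst, which blocks one face of the bound enal. The step needs endo over exo selectivity and one enal face, both of which complexation of the formyl group to the bulky chiral Lewis acid should secure, and enough diene reactivity, for which the butadiene-like HOMO of the 1-alkyl-4-ester diene, the Thorpe–Ingold effect of the C4 gem-diester and intramolecularity are relied on.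

Step 7
Reactants: 11 trimethyl (5S,8R,9R,10R)-9-formyl-10-methyl-trans-octal-6-ene-4,4,8-tricarboxylate
Product: 12 trimethyl (5S,8R,9R,10R)-9-formyl-10-methyl-trans-decalin-4,4,8-tricarboxylate
Conditions: H2 (1 atm), palladium on carbon (10 wt %), EtOAc, rt
Reagents that add atoms: none
Why: Heterogeneous hydrogenation saturates the disubstituted C6=C7 alkene and leaves the aldehyde and the esters intact; no stereocentre is formed.

Step 8
Reactants: 12 trimethyl (5S,8R,9R,10R)-9-formyl-10-methyl-trans-decalin-4,4,8-tricarboxylate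
Product: 13 trimethyl (5S,8R,9R,10S)-10-methyl-9-vinyl-trans-decalin-4,4,8-tricarboxylate (C8 ester still axial)
Conditions: Zn, CH2Br2, TiCl4 (Lombardo reagent), THF/CH2Cl2, 0 °C → rt
Reagents that add atoms: dibromomethane, BrCBr
Why: Non-basic Lombardo methylenation converts the hindered, epimerisable C9 aldehyde into the vinyl group without epimerising C9 and without attacking the esters.

Step 9
Reactants: 13 trimethyl (5S,8R,9R,10S)-10-methyl-9-vinyl-trans-decalin-4,4,8-tricarboxylate
Product: 14 trimethyl (5S,8S,9R,10S)-10-methyl-9-vinyl-trans-decalin-4,4,8-tricarboxylate (C8 ester equatorial, trans to the vinyl group)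
Conditions: NaOMe (0.5 equiv), MeOH, 50 °C
Reagents that add atoms: none
Why: Methoxide-mediated ester epimerisation through the C8 enolate should move the ester from the axial position, where it is 1,3-diaxial to the C10 methyl group, to the equatorial one, which sets C8 under thermodynamic control.

Step 10
Reactants: 14 trimethyl (5S,8S,9R,10S)-10-methyl-9-vinyl-trans-decalin-4,4,8-tricarboxylate
Product: 15 [(5S,8S,9R,10S)-10-methyl-9-vinyl-trans-decalin-4,4,8-triyl]trimethanol
Conditions: LiAlH4 (4 equiv), THF, 0 °C → rt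
Reagents that add atoms: none
Why: Hydride reduction of all three methyl esters delivers the C17, C18 and C19 hydroxymethyl groups in one operation and leaves the vinyl group untouched.

Step 11
Reactants: 15 [(5S,8S,9R,10S)-10-methyl-9-vinyl-trans-decalin-4,4,8-triyl]trimethanol; 16 3-bromofuran-2(5H)-one
Product: 18 3-{2-[(1R,2S,4aS,8aS)-2,5,5-tris(hydroxymethyl)-8a-methyldecahydronaphthalen-1-yl]ethyl}furan-2(5H)-one, via O-borylated B-alkyl-9-BBN 17 (not isolated)
Conditions: 9-BBN-H (5 equiv), THF, rt → 40 °C; then aq. K3PO4 (3 mol/L), 16, PdCl2(dppf) (10 mol %), AsPh3 (10 mol %), DMF, rt → 40 °C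
Reagents that add atoms: none
Why: Excess 9-BBN first masks the three hydroxyl groups as borinates (loss of H2) and then hydroborates the vinyl group at the terminal C12, the B-alkyl Suzuki–Miyaura coupling with the α-bromobutenolide forms C12–C13, and the borinates are hydrolysed on aqueous work-up.

**Compound list**

1 | but-2-yn-1-ol | CC#CCO | starting material
2 | O-zirconated (E)-alkenylzirconocene chloride (not isolated; cyclopentadienyl rings drawn σ-bonded) | C/C(=C\CO[Zr](Cl)(C1C=CC=C1)C1C=CC=C1)[Zr](Cl)(C1C=CC=C1)C1C=CC=C1 | intermediate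
3 | (E)-3-bromobut-2-en-1-ol | C/C(Br)=C\CO | intermediate
4 | dimethyl 2-allylmalonate | C=CCC(C(=O)OC)C(=O)OC | starting material
5 | propynal | C#CC=O | starting material
6 | dimethyl 2-allyl-2-[(E)-3-oxoprop-1-en-1-yl]malonate | C=CCC(/C=C/C=O)(C(=O)OC)C(=O)OC | intermediate
7 | dimethyl 2-allyl-2-[(1E,3E)-5-methoxy-5-oxopenta-1,3-dien-1-yl]malonate | C=CCC(/C=C/C=C/C(=O)OC)(C(=O)OC)C(=O)OC | intermediate
8 | B-alkyl-9-BBN from 7 (not isolated) | COC(=O)/C=C/C=C/C(CCCB1C2CCCC1CCC2)(C(=O)OC)C(=O)OC | intermediate
9 | dimethyl 2-[(E)-6-hydroxy-4-methylhex-4-en-1-yl]-2-[(1E,3E)-5-methoxy-5-oxopenta-1,3-dien-1-yl]malonate | COC(=O)/C=C/C=C/C(CCC/C(C)=C/CO)(C(=O)OC)C(=O)OC | intermediate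
10 | dimethyl 2-[(1E,3E)-5-methoxy-5-oxopenta-1,3-dien-1-yl]-2-[(E)-4-methyl-6-oxohex-4-en-1-yl]malonate | COC(=O)/C=C/C=C/C(CCC/C(C)=C/C=O)(C(=O)OC)C(=O)OC | intermediate
11 | trimethyl (5S,8R,9R,10R)-9-formyl-10-methyl-trans-octal-6-ene-4,4,8-tricarboxylate | C[C@@]12CCCC(C(=O)OC)(C(=O)OC)[C@H]1C=C[C@@H](C(=O)OC)[C@H]2C=O | intermediate
12 | trimethyl (5S,8R,9R,10R)-9-formyl-10-methyl-trans-decalin-4,4,8-tricarboxylate | C[C@@]12CCCC(C(=O)OC)(C(=O)OC)[C@H]1CC[C@@H](C(=O)OC)[C@H]2C=O | intermediate
13 | trimethyl (5S,8R,9R,10S)-10-methyl-9-vinyl-trans-decalin-4,4,8-tricarboxylate | C[C@@]12CCCC(C(=O)OC)(C(=O)OC)[C@H]1CC[C@@H](C(=O)OC)[C@H]2C=C | intermediate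
14 | trimethyl (5S,8S,9R,10S)-10-methyl-9-vinyl-trans-decalin-4,4,8-tricarboxylate | C[C@@]12CCCC(C(=O)OC)(C(=O)OC)[C@H]1CC[C@H](C(=O)OC)[C@H]2C=C | intermediate
15 | [(5S,8S,9R,10S)-10-methyl-9-vinyl-trans-decalin-4,4,8-triyl]trimethanol | C[C@@]12CCCC(CO)(CO)[C@H]1CC[C@H](CO)[C@H]2C=C | intermediate
16 | 3-bromofuran-2(5H)-one | O=C1OCC=C1Br | starting material
17 | tris(O-boryl) B-alkyl-9-BBN from 15 (not isolated) | C[C@@]12CCCC(COB3C4CCCC3CCC4)(COB3C4CCCC3CCC4)[C@H]1CC[C@H](COB1C3CCCC1CCC3)[C@H]2CCB1C2CCCC1CCC2 | intermediate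
18 | 3-{2-[(1R,2S,4aS,8aS)-2,5,5-tris(hydroxymethyl)-8a-methyldecahydronaphthalen-1-yl]ethyl}furan-2(5H)-one, (5S,8S,9R,10S) in labdane numbering | C[C@@]12CCCC(CO)(CO)[C@H]1CC[C@H](CO)[C@H]2CCC1=CCOC1=O | target

**Step count and risks**

Total step count: 11. Longest linear sequence: 10 steps (4 → 18, steps 2–11); step 1 makes the side fragment 3.

Steps most likely to fail:

1. Step 6 (proposed new method). What may go wrong: the cycloaddition of the hindered β,β-disubstituted enal with the ester-deactivated diene may be too slow at temperatures where the chiral Lewis acid still discriminates the enal faces, so that a background pathway or acid-induced isomerisation of the enal geometry erodes enantiomeric and diastereomeric purity. Fallback with known chemistry, setting out from 10: cyclisation with the achiral Lewis acid Me2AlCl (1.1 equiv, CH2Cl2, –78 → 0 °C; Lewis-acid-promoted endo-selective intramolecular Diels–Alder reaction of a trienal) should give the racemic adduct rac-11 F1. Condensation of F1 with (1R,2R)-N,N'-dimethyl-1,2-diphenylethane-1,2-diamine (Et2O, 4 Å molecular sieves, rt) should give two diastereomeric imidazolidines, the aminal of 11 F2 and the aminal of ent-11 F3, to be separated by chromatography or crystallisation. Mild hydrolysis of F2 (aq. HCl 0.5 mol/L, Et2O, 0 °C) releases the aldehyde and returns to the route at 11.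

2. Step 11. What may go wrong: the three hydroxyl groups may consume the borane and leave hydroboration incomplete, or base-induced ring opening and oligomerisation of the bromobutenolide and protodeboronation may outpace transmetalation. Fallback setting out from 15:
   - Silylation (TESCl, imidazole, DMF) gives the tris(triethylsilyl) ether of 15 F4.
   - Hydroboration with 9-BBN-H gives the B-alkyl-9-BBN F5, which is oxidised in the same flask (NaBO3·4H2O) to the C12 primary alcohol F6.
   - CBr4/PPh3 converts F6 into the C12 bromide F7.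
   - Alkylation of the lithium enolate of 3-(phenylsulfanyl)dihydrofuran-2(3H)-one (LDA, THF/HMPA, –78 → 0 °C) with F7 gives the α-(phenylsulfanyl) lactone F8.
   - Oxidation (mCPBA, CH2Cl2, –78 °C) gives the sulfoxide F9, and thermal syn-elimination (toluene, 110 °C) should give the endocyclic butenolide, the tris(triethylsilyl) ether of 18 F10.
   - HF·pyridine in THF removes the silyl groups and the fallback arrives at 18.

3. Step 2. What may go wrong: base-induced oligomerisation of propynal, 1,2-addition competing with conjugate addition at the substituted malonate carbon, or incomplete equilibration of the enal geometry. Fallback setting out from 4: conjugate addition to tert-butyl propiolate (NaH 10 mol %, THF, then DABCO) gives the (E)-acrylate, 1-tert-butyl ester F11. CF3CO2H in CH2Cl2 cleaves only the tert-butyl ester to the acrylic acid F12. Oxalyl chloride with catalytic DMF gives the acid chloride F13. Reduction with LiAlH(Ot-Bu)3 (THF, –78 °C) stops at the aldehyde and returns to the route at 6.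

Further compounds
F1 | step 6 | racemic adduct rac-11 (both enantiomers shown) | C[C@@]12CCCC(C(=O)OC)(C(=O)OC)[C@H]1C=C[C@@H](C(=O)OC)[C@H]2C=O.C[C@]12CCCC(C(=O)OC)(C(=O)OC)[C@@H]1C=C[C@H](C(=O)OC)[C@@H]2C=O
F2 | step 6 | (4R,5R)-1,3-dimethyl-4,5-diphenylimidazolidin-2-yl aminal of 11 | C[C@@]12CCCC(C(=O)OC)(C(=O)OC)[C@H]1C=C[C@@H](C(=O)OC)[C@H]2C1N(C)[C@H](c2ccccc2)[C@@H](c2ccccc2)N1C
F3 | step 6 | (4R,5R)-1,3-dimethyl-4,5-diphenylimidazolidin-2-yl aminal of ent-11 | C[C@]12CCCC(C(=O)OC)(C(=O)OC)[C@@H]1C=C[C@H](C(=O)OC)[C@@H]2C1N(C)[C@H](c2ccccc2)[C@@H](c2ccccc2)N1C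
F4 | step 11 | tris(triethylsilyl) ether of 15 | C[C@@]12CCCC(CO[Si](CC)(CC)CC)(CO[Si](CC)(CC)CC)[C@H]1CC[C@H](CO[Si](CC)(CC)CC)[C@H]2C=C
F5 | step 11 | B-alkyl-9-BBN from F4 (not isolated) | C[C@@]12CCCC(CO[Si](CC)(CC)CC)(CO[Si](CC)(CC)CC)[C@H]1CC[C@H](CO[Si](CC)(CC)CC)[C@H]2CCB1C2CCCC1CCC2
F6 | step 11 | C12 primary alcohol, tris(triethylsilyl) ether | C[C@@]12CCCC(CO[Si](CC)(CC)CC)(CO[Si](CC)(CC)CC)[C@H]1CC[C@H](CO[Si](CC)(CC)CC)[C@H]2CCO
F7 | step 11 | C12 bromide, tris(triethylsilyl) ether | C[C@@]12CCCC(CO[Si](CC)(CC)CC)(CO[Si](CC)(CC)CC)[C@H]1CC[C@H](CO[Si](CC)(CC)CC)[C@H]2CCBr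
F8 | step 11 | α-(phenylsulfanyl) lactone (mixture at C13) | C[C@@]12CCCC(CO[Si](CC)(CC)CC)(CO[Si](CC)(CC)CC)[C@H]1CC[C@H](CO[Si](CC)(CC)CC)[C@H]2CCC1(Sc2ccccc2)CCOC1=O
F9 | step 11 | α-(phenylsulfinyl) lactone (sulfoxide) | C[C@@]12CCCC(CO[Si](CC)(CC)CC)(CO[Si](CC)(CC)CC)[C@H]1CC[C@H](CO[Si](CC)(CC)CC)[C@H]2CCC1(S(=O)c2ccccc2)CCOC1=O
F10 | step 11 | tris(triethylsilyl) ether of 18 | C[C@@]12CCCC(CO[Si](CC)(CC)CC)(CO[Si](CC)(CC)CC)[C@H]1CC[C@H](CO[Si](CC)(CC)CC)[C@H]2CCC1=CCOC1=O
F11 | step 2 | 1-tert-butyl 3,3-dimethyl (E)-hexa-1,5-diene-1,3,3-tricarboxylate | C=CCC(/C=C/C(=O)OC(C)(C)C)(C(=O)OC)C(=O)OC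
F12 | step 2 | (E)-4,4-bis(methoxycarbonyl)hepta-2,6-dienoic acid | C=CCC(/C=C/C(=O)O)(C(=O)OC)C(=O)OC
F13 | step 2 | dimethyl 2-allyl-2-[(E)-3-chloro-3-oxoprop-1-en-1-yl]malonate | C=CCC(/C=C/C(=O)Cl)(C(=O)OC)C(=O)OC
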